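Numbering: tetralin C1 bears the side chain (C11–C16, outward), C4 the methyl, C5 the hydroxyl, C8 the carboxyl. The saturated ring (C1–C4, C4a, C8a) with its trans C1 chain and C4 methyl is a p-menthane and is taken intact from (2R,5R)-dihydrocarvone; the benzene ring (C4a, C5–C8, C8a), whose C5 oxygen lies para to the C8 carboxyl, is built last. Cutting C6–C7 and C8–C8a gives a 2-silyloxydiene, C6=C5(OTBS)–C4a=C8a, that already carries the whole chain (C16 oxygen as benzyl ether), and a propiolate ester. In one flask, [4+2] cycloaddition and DDQ dehydrogenation close and aromatise this ring and fix the para oxygen/carboxyl pattern without touching C1, C4, C11 or C15.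

Key step: step 12

Assumption 1: dihydrocarvone is used as the single (2R,5R) (2,5-trans) isomer; material containing the C2 epimer is purified by chromatography before step 1, because that centre becomes C4 of the target.

Assumption 2: in step 2 whichever antipode of the ligand leads to the (11S) boronate is taken; the sense is confirmed on the first run, and the two antipodes are equally available.

Remark on the chain: hydroboration of the isopropenyl group ends at C12, and a three-carbon chiral bromide supplies C14–C16, so C13 is inserted by a one-carbon boronate homologation (step 3). The C16 oxygen is carried as a benzyl ether so that it can be released without touching the aryl silyl ether or the silylethyl ester.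

Step 1
Reactants: 1 (2R,5R)-2-methyl-5-(prop-1-en-2-yl)cyclohexan-1-one [(2R,5R)-dihydrocarvone]
Product: 2 (6R,9R)-6-methyl-9-(prop-1-en-2-yl)-1,4-dioxaspiro[4.5]decane
Conditions: Me3SiOCH2CH2OSiMe3, Me3SiOTf (2 mol %), CH2Cl2, −78 °C; pyridine quench
Reagents that add atoms: 1,2-bis(trimethylsilyloxy)ethane, C[Si](C)(C)OCCO[Si](C)(C)C
Why: Silyl triflate-catalysed transfer ketalisation runs at low temperature without enolising the ketone, so the epimerisable centre alpha to the carbonyl (future C4) should keep its configuration and the isopropenyl group is left alone.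

Step 2
Reactants: 2 (6R,9R)-6-methyl-9-(prop-1-en-2-yl)-1,4-dioxaspiro[4.5]decane
Product: 3 4,4,5,5-tetramethyl-2-{(2S)-2-[(6R,9R)-6-methyl-1,4-dioxaspiro[4.5]decan-9-yl]propyl}-1,3,2-dioxaborolane
Conditions: HBpin, CuCl (5 mol %), DTBM-SEGPHOS (5.5 mol %, using the enantiomer that gives 3), KOt-Bu (10 mol %), THF, rt
Reagents that add atoms: pinacolborane, CC1(C)OBOC1(C)C
Why: Copper hydride-catalysed anti-Markovnikov hydroboration of a 1,1-disubstituted alkene places copper, then boron, on terminal C12 and hydrogen on C11, whose configuration is set in the hydrocupration by the chiral bisphosphine distinguishing the methyl group from the branched ring carbon, the two flanking ring methylenes giving the substrate little bias of its own.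

Step 3
Reactants: 3 4,4,5,5-tetramethyl-2-{(2S)-2-[(6R,9R)-6-methyl-1,4-dioxaspiro[4.5]decan-9-yl]propyl}-1,3,2-dioxaborolane
Product: 5 (3S)-3-[(6R,9R)-6-methyl-1,4-dioxaspiro[4.5]decan-9-yl]butan-1-ol, via homologated C13 pinacol boronate 4 (not isolated)
Conditions: BrCH2Cl, n-BuLi, THF, −78 °C → rt; then NaOH, H2O2, THF/H2O, 0 °C → rt
Reagents that add atoms: bromochloromethane, ClCBr; hydrogen peroxide, OO
Why: Matteson one-carbon homologation, in which (chloromethyl)lithium made in the flask adds to boron and the alkyl group migrates with loss of chloride to insert C13, is followed by alkaline peroxide oxidation of the C–B bond to the primary alcohol, neither event involving C11.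

Step 4
Reactants: 5 (3S)-3-[(6R,9R)-6-methyl-1,4-dioxaspiro[4.5]decan-9-yl]butan-1-ol
Product: 6 (6R,9R)-9-[(2S)-4-iodobutan-2-yl]-6-methyl-1,4-dioxaspiro[4.5]decane
Conditions: I2, PPh3, imidazole, CH2Cl2, 0 °C → rt
Reagents that add atoms: iodine, II
Why: Appel-type iodination of a primary alcohol, buffered by imidazole so that the dioxolane should survive.

Step 5
Reactants: 7 (2S)-3-bromo-2-methylpropan-1-ol
Product: 8 {[(2S)-3-bromo-2-methylpropoxy]methyl}benzene
Conditions: BnOC(=NH)CCl3, TfOH (cat.), cyclohexane/CH2Cl2, 0 °C → rt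
Reagents that add atoms: benzyl 2,2,2-trichloroacetimidate, N=C(OCc1ccccc1)C(Cl)(Cl)Cl
Why: Acid-catalysed O-benzylation with the trichloroacetimidate avoids base, which could cyclise or eliminate the bromo alcohol, and does not involve the stereocentre (future C15).

Step 6
Reactants: 6 (6R,9R)-9-[(2S)-4-iodobutan-2-yl]-6-methyl-1,4-dioxaspiro[4.5]decane; 8 {[(2S)-3-bromo-2-methylpropoxy]methyl}benzene
Product: 10 (6R,9R)-9-[(2S,6R)-7-(benzyloxy)-6-methylheptan-2-yl]-6-methyl-1,4-dioxaspiro[4.5]decane, via Grignard reagent 9 (not isolated)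
Conditions: 8, Mg, THF, 40 °C; then 6, Li2CuCl4 (5 mol %), THF, −20 °C → rt
Reagents that add atoms: none
Why: Copper-catalysed sp3–sp3 cross-coupling of a primary alkyl iodide with a primary alkyl Grignard reagent forms C13–C14, both stereocentres being one carbon removed from the reacting centres and the ketal and benzyl ether inert.

Step 7
Reactants: 10 (6R,9R)-9-[(2S,6R)-7-(benzyloxy)-6-methylheptan-2-yl]-6-methyl-1,4-dioxaspiro[4.5]decane
Product: 11 (2R,5R)-5-[(2S,6R)-7-(benzyloxy)-6-methylheptan-2-yl]-2-methylcyclohexan-1-one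
Conditions: PPTS (20 mol %), acetone/H2O (9:1), 55 °C
Reagents that add atoms: water, O
Why: Weakly acidic hydrolysis (transketalisation into acetone) of the dioxolane should not enolise the liberated ketone, so C4 stays trans to the C1 substituent, which is also the more stable arrangement.

Step 8
Reactants: 11 (2R,5R)-5-[(2S,6R)-7-(benzyloxy)-6-methylheptan-2-yl]-2-methylcyclohexan-1-one
Product: 13 (3S,6R)-3-[(2S,6R)-7-(benzyloxy)-6-methylheptan-2-yl]-6-methylcyclohex-1-en-1-yl trifluoromethanesulfonate, via lithium enolate 12 (not isolated)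
Conditions: LiN(iPr)2 (1.1 equiv, ketone added to base), THF, −78 °C; then N-(5-chloropyridin-2-yl)triflimide, −78 → −20 °C
Reagents that add atoms: N-(5-chloropyridin-2-yl)-1,1,1-trifluoro-N-(trifluoromethanesulfonyl)methanesulfonamide, FC(F)(F)S(=O)(=O)N(c1ccc(Cl)cn1)S(=O)(=O)C(F)(F)F
Why: Kinetic enolisation with the hindered amide base removes a proton from the methylene C8a and not from the methine C4, and O-triflation of the enolate at low temperature fixes the C4a=C8a double bond and with it the C4 configuration.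

Step 9
Reactants: 13 (3S,6R)-3-[(2S,6R)-7-(benzyloxy)-6-methylheptan-2-yl]-6-methylcyclohex-1-en-1-yl trifluoromethanesulfonate
Product: 15 1-{(3S,6R)-3-[(2S,6R)-7-(benzyloxy)-6-methylheptan-2-yl]-6-methylcyclohex-1-en-1-yl}ethan-1-one, via 2-ethoxydiene 14 (not isolated)
Conditions: Bu3SnC(OEt)=CH2, Pd(PPh3)4 (5 mol %), LiCl, THF, 65 °C; then 0.5 M HCl, THF, 0 °C
Reagents that add atoms: tributyl(1-ethoxyethenyl)stannane, CCCC[Sn](CCCC)(CCCC)C(=C)OCC; water, O
Why: Stille coupling of the enol triflate with the 1-ethoxyvinylstannane (an acetyl anion equivalent) and brief cold acid hydrolysis of the enol ether give the conjugated methyl ketone (C5, C6) with the double bond held at C4a=C8a and too little acid contact to dienolise towards C1.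

Step 10
Reactants: 15 1-{(3S,6R)-3-[(2S,6R)-7-(benzyloxy)-6-methylheptan-2-yl]-6-methylcyclohex-1-en-1-yl}ethan-1-one
Product: 16 tert-butyl[(1-{(3S,6R)-3-[(2S,6R)-7-(benzyloxy)-6-methylheptan-2-yl]-6-methylcyclohex-1-en-1-yl}ethenyl)oxy]dimethylsilane
Conditions: TBSOTf, Et3N, CH2Cl2, 0 °C
Reagents that add atoms: tert-butyldimethylsilyl trifluoromethanesulfonate, CC(C)(C)[Si](C)(C)OS(=O)(=O)C(F)(F)F
Why: Soft enolisation of the methyl ketone (silyl triflate on oxygen, amine removing a proton) takes the kinetically favoured proton of the C6 methyl group and not the gamma proton at C1, giving the cross-conjugated 2-silyloxydiene with C1 intact.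

Step 11
Reactants: 17 prop-2-ynoic acid (propiolic acid)
Product: 18 2-(trimethylsilyl)ethyl prop-2-ynoate
Conditions: Me3SiCH2CH2OH, DCC, DMAP (5 mol %), CH2Cl2, −20 → 0 °C
Reagents that add atoms: 2-(trimethylsilyl)ethanol, C[Si](C)(C)CCO
Why: Steglich (carbodiimide) esterification at low temperature, where acyl transfer to the alcohol should outrun conjugate addition of the catalyst to the alkyne.

Step 12
Reactants: 16 tert-butyl[(1-{(3S,6R)-3-[(2S,6R)-7-(benzyloxy)-6-methylheptan-2-yl]-6-methylcyclohex-1-en-1-yl}ethenyl)oxy]dimethylsilane; 18 2-(trimethylsilyl)ethyl prop-2-ynoate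
Product: 20 2-(trimethylsilyl)ethyl (5R,8S)-8-[(2S,6R)-7-(benzyloxy)-6-methylheptan-2-yl]-4-[(tert-butyldimethylsilyl)oxy]-5-methyl-5,6,7,8-tetrahydronaphthalene-1-carboxylate, via cyclohexa-1,4-diene cycloadduct 19 (not isolated)
Conditions: 18 (3 equiv), BHT (cat.), PhMe, 120 °C, sealed tube; cool, then DDQ (1.2 equiv), PhMe, 0 °C → rt
Reagents that add atoms: none
Why: The electron-rich 2-silyloxydiene in its s-cis form and the electron-poor alkyne combine in a concerted, asynchronous thermal [4+2] cycloaddition (diene HOMO, dienophile LUMO) that forms C6–C7 and C8–C8a; the closest known reaction type is the Diels–Alder benzannulation of 2-silyloxy-1,3-dienes with alkynoates followed by quinone dehydrogenation. The new six-membered ring (C4a, C5, C6, C7, C8, C8a) closes by this intermolecular cycloaddition across the C4a–C8a bond of the existing ring, so it is fused from the outset. DDQ then abstracts hydride from a doubly allylic carbon of the 1,4-diene (C6 or C8a), and loss of the remaining proton should give the arene with the silyl ether still in place. No new stereocentre remains, since C8a, the only one formed, becomes aromatic, and C1, C4, C11 and C15 take no part. The step needs regioselectivity, which is secured twice over: the largest HOMO coefficient lies on C6 (beta carbon of the enol ether), which bonds to the alkyne beta carbon, and the alkyl-substituted terminus C8a takes the ester-bearing carbon, so the carboxyl ends at C8, para to the C5 oxygen. Bond formation at the hindered C8a lags behind that at C6 in the transition state, so the neighbouring C1 substituent should slow the reaction without redirecting it.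

Step 13
Reactants: 20 2-(trimethylsilyl)ethyl (5R,8S)-8-[(2S,6R)-7-(benzyloxy)-6-methylheptan-2-yl]-4-[(tert-butyldimethylsilyl)oxy]-5-methyl-5,6,7,8-tetrahydronaphthalene-1-carboxylate
Product: 21 2-(trimethylsilyl)ethyl (5R,8S)-4-[(tert-butyldimethylsilyl)oxy]-8-[(2S,6R)-7-hydroxy-6-methylheptan-2-yl]-5-methyl-5,6,7,8-tetrahydronaphthalene-1-carboxylate
Conditions: H2 (1 atm), Pd/C (10 wt % palladium on carbon), EtOAc, rt
Reagents that add atoms: none
Why: Hydrogenolysis of the benzyl ether over palladium meets no alkene now that the ring is aromatic, and the aryl silyl ether and the silylethyl ester should be stable in the aprotic solvent.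

Step 14
Reactants: 21 2-(trimethylsilyl)ethyl (5R,8S)-4-[(tert-butyldimethylsilyl)oxy]-8-[(2S,6R)-7-hydroxy-6-methylheptan-2-yl]-5-methyl-5,6,7,8-tetrahydronaphthalene-1-carboxylate; 22 4-methylpent-3-enoic acid
Product: 23 2-(trimethylsilyl)ethyl (5R,8S)-4-[(tert-butyldimethylsilyl)oxy]-5-methyl-8-{(2S,6R)-6-methyl-7-[(4-methylpent-3-enoyl)oxy]heptan-2-yl}-5,6,7,8-tetrahydronaphthalene-1-carboxylate
Conditions: PPh3, DIAD, THF, 0 °C → rt
Reagents that add atoms: none
Why: In the Mitsunobu esterification the carboxylate displaces the activated primary C16 oxygen, so no activated acyl species forms, the beta,gamma double bond has no path into conjugation, and C15 is not involved.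

Step 15
Reactants: 23 2-(trimethylsilyl)ethyl (5R,8S)-4-[(tert-butyldimethylsilyl)oxy]-5-methyl-8-{(2S,6R)-6-methyl-7-[(4-methylpent-3-enoyl)oxy]heptan-2-yl}-5,6,7,8-tetrahydronaphthalene-1-carboxylate
Product: 24 (5R,8S)-4-hydroxy-5-methyl-8-{(2S,6R)-6-methyl-7-[(4-methylpent-3-enoyl)oxy]heptan-2-yl}-5,6,7,8-tetrahydronaphthalene-1-carboxylic acid (target)
Conditions: tris(dimethylamino)sulfonium difluorotrimethylsilicate (TASF, 3 equiv), DMF, 0 °C → rt; then dilute aq. HCl to pH 3
Reagents that add atoms: none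
Why: Fluoride-induced desilylation in one operation frees the phenoxide and fragments the 2-(trimethylsilyl)ethyl ester to carboxylate, ethene and fluorosilane by attack at silicon, far from the hindered carbonyl, while the anhydrous, weakly basic fluoride source should spare the alkyl ester and its beta,gamma alkene.

Compound list
1 | (2R,5R)-2-methyl-5-(prop-1-en-2-yl)cyclohexan-1-one | C[C@@H]1CC[C@@H](C(C)=C)CC1=O | starting material
2 | (6R,9R)-6-methyl-9-(prop-1-en-2-yl)-1,4-dioxaspiro[4.5]decane | C[C@@H]1CC[C@@H](C(C)=C)CC12OCCO2 | intermediate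
3 | 4,4,5,5-tetramethyl-2-{(2S)-2-[(6R,9R)-6-methyl-1,4-dioxaspiro[4.5]decan-9-yl]propyl}-1,3,2-dioxaborolane | CC1(C)OB(C[C@H](C)[C@@H]2CC[C@@H](C)C3(C2)OCCO3)OC1(C)C | intermediate
4 | 4,4,5,5-tetramethyl-2-{(3S)-3-[(6R,9R)-6-methyl-1,4-dioxaspiro[4.5]decan-9-yl]butyl}-1,3,2-dioxaborolane | CC1(C)OB(CC[C@H](C)[C@@H]2CC[C@@H](C)C3(C2)OCCO3)OC1(C)C | intermediate (not isolated)
5 | (3S)-3-[(6R,9R)-6-methyl-1,4-dioxaspiro[4.5]decan-9-yl]butan-1-ol | OCC[C@H](C)[C@@H]1CC[C@@H](C)C2(C1)OCCO2 | intermediate
6 | (6R,9R)-9-[(2S)-4-iodobutan-2-yl]-6-methyl-1,4-dioxaspiro[4.5]decane | ICC[C@H](C)[C@@H]1CC[C@@H](C)C2(C1)OCCO2 | intermediate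
7 | (2S)-3-bromo-2-methylpropan-1-ol | OC[C@H](C)CBr | starting material
8 | {[(2S)-3-bromo-2-methylpropoxy]methyl}benzene | c1ccccc1COC[C@H](C)CBr | intermediate
9 | [(2S)-3-(benzyloxy)-2-methylpropyl]magnesium bromide | c1ccccc1COC[C@H](C)C[Mg]Br | intermediate (not isolated)
10 | (6R,9R)-9-[(2S,6R)-7-(benzyloxy)-6-methylheptan-2-yl]-6-methyl-1,4-dioxaspiro[4.5]decane | c1ccccc1COC[C@H](C)CCC[C@H](C)[C@@H]1CC[C@@H](C)C2(C1)OCCO2 | intermediate
11 | (2R,5R)-5-[(2S,6R)-7-(benzyloxy)-6-methylheptan-2-yl]-2-methylcyclohexan-1-one | c1ccccc1COC[C@H](C)CCC[C@H](C)[C@@H]1CC[C@@H](C)C(=O)C1 | intermediate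
12 | lithium (3S,6R)-3-[(2S,6R)-7-(benzyloxy)-6-methylheptan-2-yl]-6-methylcyclohex-1-en-1-olate | c1ccccc1COC[C@H](C)CCC[C@H](C)[C@@H]1CC[C@@H](C)C(O[Li])=C1 | intermediate (not isolated)
13 | (3S,6R)-3-[(2S,6R)-7-(benzyloxy)-6-methylheptan-2-yl]-6-methylcyclohex-1-en-1-yl trifluoromethanesulfonate | c1ccccc1COC[C@H](C)CCC[C@H](C)[C@@H]1CC[C@@H](C)C(OS(=O)(=O)C(F)(F)F)=C1 | intermediate
14 | (3S,6R)-3-[(2S,6R)-7-(benzyloxy)-6-methylheptan-2-yl]-1-(1-ethoxyethenyl)-6-methylcyclohex-1-ene | c1ccccc1COC[C@H](C)CCC[C@H](C)[C@@H]1CC[C@@H](C)C(C(=C)OCC)=C1 | intermediate (not isolated)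
15 | 1-{(3S,6R)-3-[(2S,6R)-7-(benzyloxy)-6-methylheptan-2-yl]-6-methylcyclohex-1-en-1-yl}ethan-1-one | c1ccccc1COC[C@H](C)CCC[C@H](C)[C@@H]1CC[C@@H](C)C(C(C)=O)=C1 | intermediate
16 | tert-butyl[(1-{(3S,6R)-3-[(2S,6R)-7-(benzyloxy)-6-methylheptan-2-yl]-6-methylcyclohex-1-en-1-yl}ethenyl)oxy]dimethylsilane | c1ccccc1COC[C@H](C)CCC[C@H](C)[C@@H]1CC[C@@H](C)C(C(=C)O[Si](C)(C)C(C)(C)C)=C1 | intermediate (key-step precursor)
17 | prop-2-ynoic acid | C#CC(=O)O | starting material
18 | 2-(trimethylsilyl)ethyl prop-2-ynoate | C#CC(=O)OCC[Si](C)(C)C | intermediate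
19 | 2-(trimethylsilyl)ethyl (5R,8S)-8-[(2S,6R)-7-(benzyloxy)-6-methylheptan-2-yl]-4-[(tert-butyldimethylsilyl)oxy]-5-methyl-3,5,6,7,8,8a-hexahydronaphthalene-1-carboxylate (C8a not controlled) | c1ccccc1COC[C@H](C)CCC[C@H](C)[C@@H]1CC[C@@H](C)C2=C(O[Si](C)(C)C(C)(C)C)CC=C(C(=O)OCC[Si](C)(C)C)C12 | intermediate (not isolated)
20 | 2-(trimethylsilyl)ethyl (5R,8S)-8-[(2S,6R)-7-(benzyloxy)-6-methylheptan-2-yl]-4-[(tert-butyldimethylsilyl)oxy]-5-methyl-5,6,7,8-tetrahydronaphthalene-1-carboxylate | c1ccccc1COC[C@H](C)CCC[C@H](C)[C@@H]1CC[C@@H](C)c2c(O[Si](C)(C)C(C)(C)C)ccc(C(=O)OCC[Si](C)(C)C)c21 | intermediate (key-step product)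
21 | 2-(trimethylsilyl)ethyl (5R,8S)-4-[(tert-butyldimethylsilyl)oxy]-8-[(2S,6R)-7-hydroxy-6-methylheptan-2-yl]-5-methyl-5,6,7,8-tetrahydronaphthalene-1-carboxylate | OC[C@H](C)CCC[C@H](C)[C@@H]1CC[C@@H](C)c2c(O[Si](C)(C)C(C)(C)C)ccc(C(=O)OCC[Si](C)(C)C)c21 | intermediate
22 | 4-methylpent-3-enoic acid | CC(C)=CCC(=O)O | starting material
23 | 2-(trimethylsilyl)ethyl (5R,8S)-4-[(tert-butyldimethylsilyl)oxy]-5-methyl-8-{(2S,6R)-6-methyl-7-[(4-methylpent-3-enoyl)oxy]heptan-2-yl}-5,6,7,8-tetrahydronaphthalene-1-carboxylate | CC(C)=CCC(=O)OC[C@H](C)CCC[C@H](C)[C@@H]1CC[C@@H](C)c2c(O[Si](C)(C)C(C)(C)C)ccc(C(=O)OCC[Si](C)(C)C)c21 | intermediate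
24 | (5R,8S)-4-hydroxy-5-methyl-8-{(2S,6R)-6-methyl-7-[(4-methylpent-3-enoyl)oxy]heptan-2-yl}-5,6,7,8-tetrahydronaphthalene-1-carboxylic acid | CC(C)=CCC(=O)OC[C@H](C)CCC[C@H](C)[C@@H]1CC[C@@H](C)c2c(O)ccc(C(=O)O)c21 | target

Total step count: 15. Longest linear sequence: 13 steps (steps 1, 2, 3, 4, 6, 7, 8, 9, 10, 12, 13, 14, 15).

Steps most likely to fail

Step 12. Ring closure at C8a, which is flanked by the C1 substituent, may be so slow that hydrolysis of the silyl enol ether or oligomerisation of the propiolate overtakes it, and some aryl silyl ether may be lost during the quinone oxidation. The fallback sets out from diene 16 and uses a far more electron-poor alkyne of the same regiochemical preference, propynal (C#CC=O, freshly made from propargyl alcohol), in toluene at 40–60 °C. This should give the hexahydronaphthalene-1-carbaldehyde cycloadduct F1, which DDQ dehydrogenates in the same flask to the aryl aldehyde F2. Chlorite oxidation (NaClO2, NaH2PO4, 2-methylbut-2-ene, t-BuOH/H2O) then gives the benzoic acid F3. Mitsunobu O-alkylation with 2-(trimethylsilyl)ethanol (PPh3, DIAD, THF) takes place at the alcohol carbon, so the hindered carbonyl is not the reaction site, and it returns to the route at compound 20.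

Step 2. Facial discrimination in the hydrocupration may be insufficient if the chiral catalyst and the C1 stereocentre are mismatched, leaving C11 epimers that are hard to separate. The fallback sets out from ketal 2 and builds C11 on an enoate instead. Ozonolysis (O3, CH2Cl2/MeOH, −78 °C, then Me2S) gives the methyl ketone F4. Horner–Wadsworth–Emmons olefination (triethyl phosphonoacetate, NaH, THF) gives the (E)-enoate F5 after removal of the minor geometric isomer. Enantioselective copper hydride conjugate reduction (Cu(OAc)2, p-tol-BINAP in the antipode found to give 3S, polymethylhydrosiloxane, t-BuOH, toluene) gives the saturated ester F6. Reduction with LiAlH4 in THF comes back to the route at alcohol 5, so step 3 is bypassed as well.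

Step 15. Fluoride may be basic enough to move the beta,gamma double bond of the side-chain ester into conjugation, or to cleave that ester, before the silylethyl ester has fragmented. The fallback reverses the last operations and sets out from alcohol 21. Bu4NF in THF removes both silicon groups while no sensitive ester is present and gives the dihydroxy acid F7. Lipase-catalysed esterification with acid 22 (immobilised Candida antarctica lipase B, 4 Å molecular sieves, toluene, 45 °C) should acylate only the primary aliphatic hydroxyl, since the phenol and the hindered aromatic carboxyl are poor substrates, and arrives directly at target 24.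

Further compounds
F1 | step 12 | (5R,8S)-8-[(2S,6R)-7-(benzyloxy)-6-methylheptan-2-yl]-4-[(tert-butyldimethylsilyl)oxy]-5-methyl-3,5,6,7,8,8a-hexahydronaphthalene-1-carbaldehyde (not isolated) | c1ccccc1COC[C@H](C)CCC[C@H](C)[C@@H]1CC[C@@H](C)C2=C(O[Si](C)(C)C(C)(C)C)CC=C(C=O)C12
F2 | step 12 | (5R,8S)-8-[(2S,6R)-7-(benzyloxy)-6-methylheptan-2-yl]-4-[(tert-butyldimethylsilyl)oxy]-5-methyl-5,6,7,8-tetrahydronaphthalene-1-carbaldehyde | c1ccccc1COC[C@H](C)CCC[C@H](C)[C@@H]1CC[C@@H](C)c2c(O[Si](C)(C)C(C)(C)C)ccc(C=O)c21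
F3 | step 12 | (5R,8S)-8-[(2S,6R)-7-(benzyloxy)-6-methylheptan-2-yl]-4-[(tert-butyldimethylsilyl)oxy]-5-methyl-5,6,7,8-tetrahydronaphthalene-1-carboxylic acid | c1ccccc1COC[C@H](C)CCC[C@H](C)[C@@H]1CC[C@@H](C)c2c(O[Si](C)(C)C(C)(C)C)ccc(C(=O)O)c21
F4 | step 2 | 1-[(6R,9R)-6-methyl-1,4-dioxaspiro[4.5]decan-9-yl]ethan-1-one | CC(=O)[C@@H]1CC[C@@H](C)C2(C1)OCCO2
F5 | step 2 | ethyl (2E)-3-[(6R,9R)-6-methyl-1,4-dioxaspiro[4.5]decan-9-yl]but-2-enoate | CCOC(=O)/C=C(\C)[C@@H]1CC[C@@H](C)C2(C1)OCCO2
F6 | step 2 | ethyl (3S)-3-[(6R,9R)-6-methyl-1,4-dioxaspiro[4.5]decan-9-yl]butanoate | CCOC(=O)C[C@H](C)[C@@H]1CC[C@@H](C)C2(C1)OCCO2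
F7 | step 15 | (5R,8S)-4-hydroxy-8-[(2S,6R)-7-hydroxy-6-methylheptan-2-yl]-5-methyl-5,6,7,8-tetrahydronaphthalene-1-carboxylic acid | OC[C@H](C)CCC[C@H](C)[C@@H]1CC[C@@H](C)c2c(O)ccc(C(=O)O)c21
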